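The data were computed with made-up constants, noise included.

The amber run, which is the asked flask followed so far, reads 49 % at 8.00 h and 53 % at 15.0 h, so it is flattening while its product stands well short of the electrophile charged.

| flask | electrophile | nucleophile | protic impurity | temperature | remark | time |
|---|---|---|---|---|---|---|
| amber | 0.50 M | 0.60 M | 0.15 M | 60 °C | the very flask that is asked about, followed so far |  |
| violet | 0.50 M | 0.60 M | 0.15 M | 55 °C | run made earlier |  |
| flask | 0.50 M | 0.600 M | 0.150 M | 60 °C |  | 25 h |

| amber: time / h | amber: product / % | violet: time / h | violet: product / % |
|---|---|---|---|
| 1.33 | 14 | 1.33 | 12 |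
| 4.00 | 36 | 4.00 | 27 |
| 8.00 | 49 | 8.00 | 39 |
| 10.0 | 49 | 10.0 | 41 |
| 15.0 | 53 | 15.0 | 48 |

(scatter of a reading: 1.5 percentage points)

- alpha: at 25 h add nucleophile, 50.0 % of the amount charged, then wait 25 h
- eta: at 25 h take out 90 % of the acid set free then present, then wait 25 h
- zeta: change nothing and wait 25 h more
- beta: at 25 h raise the temperature by 10 K, then wait 25 h

- the volume of additions can be left aside
- the earlier runs were read with a standard deviation of 1.5 percentage points

1. product, in percent of the electrophile first charged, at 25 h
2. which option adds most product ("none" when 2 percentage points or less is all one gets) (alpha / eta / zeta / beta / none)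
3. product present, in percent of the electrophile first charged, after alpha
4. product present, in percent of the electrophile first charged, after zeta

Suppose each product sets free one acid, and that acid binds a second nucleophile. Free nucleophile then reaches zero at the charge of nucleophile divided by two, over the charge of electrophile: the nucleophile ceiling C = 60.0 %, with nucleophile as limiting reagent.

Which number must you know well? Work with what is left. Let y be the product as a fraction of the electrophile charged, so the electrophile left is 1 − y and the free nucleophile left is 1 − y/C. For a second-order step, the logarithm of their ratio climbs straight with time, at a slope s.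

Take the rate first. Amber gives s = 0.118 h⁻¹ from its 4.00 h reading and 0.0929 h⁻¹ from its 15.0 h reading. Solved for y at 25 h, these give 58.7 % and 57.5 %, which lie 1.2 points apart, and the scatter of one reading is 1.5 points.

Now the temperature: violet's slope at 55 °C, 0.0637 h⁻¹, gives 54.4 % at 25 h. The protic impurity has the same charge in both runs, so comparing them does not vary it. The nucleophile charge moves C in proportion: alpha lifts it to 90.0 %, a shift of 30 points, larger than either shift above, so C is the number to know well.

So I reckon 58.1 % now and 59.8 % after zeta, and I choose alpha. The forecast says 57 %, 59 % after zeta, 82 % after alpha and alpha as best, holding that “the ceiling is about 0.30 M, or 60%”.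

The flask gives 60.0 %, 65.4 % after zeta and 79.6 % after alpha, with alpha best at 20 points gained.

    electrophile + nucleophile → acid set free + product (k = 0.270 M⁻¹ h⁻¹, Ea = 72.0 kJ mol⁻¹)
    nucleophile + acid set free ⇌ protonated nucleophile, settled at all times (K = 120 M⁻¹, ΔH = 24.0 kJ mol⁻¹)
    electrophile + protic impurity → quenched substrate (k = 0.0780 M⁻¹ h⁻¹, Ea = 65.0 kJ mol⁻¹)
    (constants at 60 °C)

Counting every form of the nucleophile, product equals C plus half the difference between free acid and free nucleophile, over the electrophile charge. At 25.0 h the flask holds 0.0461 M of acid set free and 0.0459 M of free nucleophile, so its product stands at C. The neighbour flask, left until 2.5 d, holds 0.0893 M of acid set free against 0.0228 M of free nucleophile, which puts it 6.7 points above C, and it reads 66.7 %.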